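**Retrosynthetic overview**
1. Target 28 ⇐ ketone 27 (C=O → C=CH2) ⇐ bromo keto aldehyde 24 (CHO → CH3, then epimerisation at C1) ⇐ cycloheptenol 22.
2. Key disconnection: the C4a–C5 bond of ring B is made by a bromonium-triggered 1,2-shift that contracts a seven-membered carbocycle to the six-membered ring B and sets C5 and C6; the same NBS charge brominates the phenol twice.
3. 22 ⇐ ring-closing metathesis ⇐ 21 ⇐ Ni/Cr coupling of ring-A aldehyde 13 with alkenyl triflate 20, whose Br/Cl pair comes from catalytic enantioselective bromochlorination of prenol.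
4. 13 ⇐ conjugate addition and benzylation of enone 5 ⇐ catalytic asymmetric Diels–Alder reaction. Ring order: ring A (Diels–Alder) → seven-membered ring (metathesis) → ring B (step 16, 7→6 contraction); the arene is carried intact.
5. Enabling feature: in 22 the CH(OH) carbon lies inside the seven-membered ring, between the ring-fusion CH of ring A and the ring-alkene carbon that bears the side chain (a cyclohept-2-en-1-ol). A bromonium ion on that alkene lets the oxygen lone pair push the bond between the ring-fusion CH and the carbinol carbon onto the tertiary alkene carbon, and the carbinol carbon leaves the ring as the axial CHO that becomes the C5 methyl.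

Key step: step 16

Remark (locants): bicyclic compounds use the decalin locants of 28: C1 = CH with the arylmethyl group, C2 = C(=CH2), C4a = ring-fusion CH, C5 = C(CH3)(side chain), C6 = CHBr, C8a = ring-fusion C(CH3); ring A = C1–C4, C4a, C8a; ring B = C4a–C8, C8a.
Assumption: the arylmethyl-bearing centre (C1) is introduced kinetically in the axial, epimeric sense in step 7 and is carried so until step 19 corrects it under thermodynamic control; any of the other epimer formed in step 7 converges there.

Step 1
Reactants: 1 (E)-pent-3-en-2-one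
Product: 2 (E)-2-[(triisopropylsilyl)oxy]penta-1,3-diene
Conditions: TIPSOTf, Et3N, Et2O, 0 °C to rt
Reagents that add atoms: triisopropylsilyl trifluoromethanesulfonate, CC(C)[Si](OS(=O)(=O)C(F)(F)F)(C(C)C)C(C)C
Why: Soft enolisation and O-silylation at the methyl group of the ketone should give the cross-conjugated 2-silyloxy diene with the E-propenyl unit unchanged (silyl enol ether formation).

Step 2
Reactants: 2 (E)-2-[(triisopropylsilyl)oxy]penta-1,3-diene; 3 methyl acrylate
Product: 4 methyl (1S,2R)-2-methyl-4-[(triisopropylsilyl)oxy]cyclohex-3-ene-1-carboxylate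
Conditions: AlBr3-activated o-tolyl diphenylprolinol-derived oxazaborolidine (10 mol%, enantiomer chosen to give the 1S ester), CH2Cl2, −78 °C
Reagents that add atoms: none
Why: Catalytic enantioselective Diels–Alder reaction in which the silyloxy group and the terminal methyl group both direct the ester-bearing carbon next to the methyl-bearing carbon, endo addition gives the cis adduct, and the chiral Lewis acid shields one acrylate face and so sets the ester-bearing stereocentre (the methyl-bearing one is erased in step 3).

Step 3
Reactants: 4 methyl (1S,2R)-2-methyl-4-[(triisopropylsilyl)oxy]cyclohex-3-ene-1-carboxylate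
Product: 5 methyl (1S)-2-methyl-4-oxocyclohex-2-ene-1-carboxylate
Conditions: Pd(OAc)2 (1.05 equiv), MeCN, 40 °C
Reagents that add atoms: none
Why: Saegusa–Ito oxidation, in which the palladium enolate can only β-hydride eliminate toward the methyl-bearing carbon, so the 3-methyl enone forms regiospecifically under non-basic conditions that should leave the allylic ester stereocentre untouched.

Step 4
Reactants: 5 methyl (1S)-2-methyl-4-oxocyclohex-2-ene-1-carboxylate; 6 but-3-en-1-ylmagnesium bromide
Product: 7 methyl (1S,2S)-2-(but-3-en-1-yl)-2-methyl-4-[(trimethylsilyl)oxy]cyclohex-3-ene-1-carboxylate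
Conditions: CuBr·SMe2 (10 mol%), TMSCl, HMPA, THF, −78 °C
Reagents that add atoms: chlorotrimethylsilane, C[Si](C)(C)Cl
Why: Chlorosilane-accelerated copper-catalysed conjugate addition of the Grignard reagent should deliver the butenyl group anti to the neighbouring ester substituent (trans rule for 4-substituted cyclohexenones), which sets the quaternary centre, and should trap the enolate regiospecifically before γ-deprotonation can racemise the ester-bearing carbon.

Step 5
Reactants: 8 2-methylphenol
Product: 9 2-methylphenyl pivalate
Conditions: PivCl, Et3N, DMAP (cat.), CH2Cl2, 0 °C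
Reagents that add atoms: pivaloyl chloride, CC(C)(C)C(=O)Cl
Why: Standard O-acylation; the pivalate masks the phenol during the alkylation and falls off without an extra step in step 8.

Step 6
Reactants: 9 2-methylphenyl pivalate
Product: 10 2-(bromomethyl)phenyl pivalate
Conditions: NBS, AIBN (cat.), PhCF3, 85 °C
Reagents that add atoms: N-bromosuccinimide, O=C1CCC(=O)N1Br
Why: Wohl–Ziegler benzylic bromination, for which the acylated ring is too deactivated to undergo electrophilic ring bromination.

Step 7
Reactants: 7 methyl (1S,2S)-2-(but-3-en-1-yl)-2-methyl-4-[(trimethylsilyl)oxy]cyclohex-3-ene-1-carboxylate; 10 2-(bromomethyl)phenyl pivalate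
Product: 11 methyl (1S,2S,3R)-2-(but-3-en-1-yl)-2-methyl-4-oxo-3-{[2-(pivaloyloxy)phenyl]methyl}cyclohexane-1-carboxylate
Conditions: (Me2N)3S+ Me3SiF2− (TASF, 1.1 equiv), THF, −40 °C to rt
Reagents that add atoms: none
Why: Fluoride-promoted regiospecific alkylation of a silyl enol ether, in which the benzylic bromide should enter opposite the axial methyl of the adjacent quaternary carbon and so give the benzyl group trans to that methyl (the C1 epimer relative to 28, corrected in step 19).

Step 8
Reactants: 11 methyl (1S,2S,3R)-2-(but-3-en-1-yl)-2-methyl-4-oxo-3-{[2-(pivaloyloxy)phenyl]methyl}cyclohexane-1-carboxylate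
Product: 12 triol: 2-{[2-(but-3-en-1-yl)-6-hydroxy-3-(hydroxymethyl)-2-methylcyclohexyl]methyl}phenol (ring stereocentres as in 11, new carbinol drawn trans to the ring methyl)
Conditions: LiAlH4, THF, 0 °C to rt
Reagents that add atoms: none
Why: Hydride reduction should convert the ester to the primary alcohol and the ketone to the secondary alcohol and cleave the aryl pivalate in one operation; the new carbinol configuration is not controlled and does not matter, because step 9 reoxidises it.

Step 9
Reactants: 12 triol from step 8
Product: 13 (1S,2R,3R)-2-(but-3-en-1-yl)-3-[(2-hydroxyphenyl)methyl]-2-methyl-4-oxocyclohexane-1-carbaldehyde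
Conditions: SO3·pyridine, DMSO, i-Pr2NEt, CH2Cl2, 0 °C
Reagents that add atoms: none
Why: Parikh–Doering oxidation of both alcohols under mild conditions that tolerate the free phenol and should not epimerise the aldehyde α-carbon.

Step 10
Reactants: 14 3-methylbut-2-en-1-ol
Product: 15 (2R)-2-bromo-3-chloro-3-methylbutan-1-ol
Conditions: NBS, ClTi(OiPr)3, chiral tridentate Schiff-base ligand (20 mol%, enantiomer giving the 2R product), hexanes, −20 °C
Reagents that add atoms: N-bromosuccinimide, O=C1CCC(=O)N1Br; chlorotitanium triisopropoxide, CC(C)O[Ti](Cl)(OC(C)C)OC(C)C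
Why: Catalytic enantioselective bromochlorination of an allylic alcohol bound to titanium, with anti addition, chloride at the tertiary carbon and bromine at the carbon next to the carbinol, the ligand selecting the alkene face and thus the single stereocentre.

Step 11
Reactants: 15 (2R)-2-bromo-3-chloro-3-methylbutan-1-ol
Product: 16 (2R)-2-bromo-3-chloro-3-methylbutyl trifluoromethanesulfonate
Conditions: Tf2O, 2,6-lutidine, CH2Cl2, −78 °C
Reagents that add atoms: trifluoromethanesulfonic anhydride, O=S(=O)(OS(=O)(=O)C(F)(F)F)C(F)(F)F
Why: O-Sulfonylation of the primary alcohol; the β-halogen retards ionisation of the triflate and the stereocentre is not touched.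

Step 12
Reactants: 16 (2R)-2-bromo-3-chloro-3-methylbutyl trifluoromethanesulfonate; 17 acetone N,N-dimethylhydrazone
Product: 19 (5R)-5-bromo-6-chloro-6-methylheptan-2-one, via alkylated dimethylhydrazone 18 (not isolated)
Conditions: LiN(iPr)2, THF, −78 °C; 16, −78 to −20 °C; then aq. oxalic acid, Et2O, rt
Reagents that add atoms: water, O
Why: Alkylation of the lithiated hydrazone (an acetone enolate equivalent) at the primary triflate by SN2, then mild hydrolysis; the bromine-bearing stereocentre takes no part.

Step 13
Reactants: 19 (5R)-5-bromo-6-chloro-6-methylheptan-2-one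
Product: 20 (5R)-5-bromo-6-chloro-6-methylhept-1-en-2-yl trifluoromethanesulfonate
Conditions: KN(SiMe3)2, PhNTf2, THF, −78 °C
Reagents that add atoms: N-phenylbis(trifluoromethanesulfonimide), O=S(=O)(N(c1ccccc1)S(=O)(=O)C(F)(F)F)C(F)(F)F
Why: Kinetic deprotonation at the methyl group and O-triflation should give the 1-alken-2-yl triflate, the hindered secondary bromide and tertiary chloride being inert at −78 °C.

Step 14
Reactants: 13 (1S,2R,3R)-2-(but-3-en-1-yl)-3-[(2-hydroxyphenyl)methyl]-2-methyl-4-oxocyclohexane-1-carbaldehyde; 20 (5R)-5-bromo-6-chloro-6-methylhept-1-en-2-yl trifluoromethanesulfonate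
Product: 21 (2R,3R,4S)-3-(but-3-en-1-yl)-4-[(1R,5R)-5-bromo-6-chloro-1-hydroxy-6-methyl-2-methylideneheptyl]-2-[(2-hydroxyphenyl)methyl]-3-methylcyclohexan-1-one
Conditions: CrCl2 (6 equiv), NiCl2 (2 mol%), DMF, rt
Reagents that add atoms: none
Why: Nozaki–Hiyama–Kishi coupling, in which the alkenylchromium species adds only to the aldehyde (ketone, phenol and alkyl halides are tolerated) and Felkin–Anh attack anti to the quaternary ring carbon should give the (R)-carbinol.

Step 15
Reactants: 21 allylic alcohol from step 14
Product: 22 trans-fused cycloheptenol: 2-hydroxy-3-[(3R)-3-bromo-4-chloro-4-methylpentyl]-8-[(2-hydroxyphenyl)methyl]-7-methylbicyclo[5.4.0]undec-3-en-9-one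
Conditions: second-generation Grubbs catalyst (5 mol%), CH2Cl2, 40 °C
Reagents that add atoms: none
Why: Ring-closing metathesis between the monosubstituted and the 1,1-disubstituted alkene should close the seven-membered ring as its trisubstituted cis alkene, the trans ring fusion being fixed already by the two ring-A stereocentres.

Step 16
Reactants: 22 trans-fused cycloheptenol
Product: 24 bromo keto aldehyde (ring-B decalin; 1-epi series; CHO on C5), via dibromophenol cycloheptenol 23 (not isolated)
Conditions: NBS (3.1 equiv in two portions), NaHCO3, CH2Cl2–HFIP 4:1, −40 to 0 °C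
Reagents that add atoms: N-bromosuccinimide, O=C1CCC(=O)N1Br
Why: Proposed new method: the first two equivalents of NBS brominate the free phenol at its open para and ortho positions (23), the third forms a bromonium ion on the only alkene, and the hydroxyl lone pair then drives a semipinacol 1,2-shift of the ring bond between the ring-fusion CH and the carbinol carbon onto the tertiary bromonium carbon, so that the seven-membered ring contracts to ring B and the carbinol carbon is expelled as an aldehyde. The closest known reaction types are the halonium-induced semipinacol rearrangement of allylic alcohols (aryl or alkyl shift, ring expansion of 1-alkenylcycloalkanols) and the Lewis-acid ring contraction of cyclic 2,3-epoxy alcohols; to my knowledge a bromonium-triggered ring-bond shift in a secondary cyclohept-2-enol, combined with arene bromination, has no direct precedent. Ring B is closed not by a cyclisation but by a suprafacial 1,2-alkyl shift (three-centre transition state, net 7→6 contraction) with retention at the migrating ring-fusion carbon. C6 and the quaternary C5 are set together by anti addition of bromine and the migrating carbon across the cis ring alkene, which puts bromine equatorial and anti to the new ring bond, the formyl group axial and the side chain equatorial. The sense relative to ring A should follow from a chair-like transition state for the nascent ring B, with the migrating bond perpendicular to the alkene plane and bromine delivered to the opposite face. Ring-bond rather than hydride migration is favoured because the seven-membered ring holds the carbinol hydrogen near the alkene plane, and chemoselectivity rests on the absence of any other alkene and on slow α-bromination of the ketone under bicarbonate buffering.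

Step 17
Reactants: 24 bromo keto aldehyde
Product: 25 aldehyde N-tosylhydrazone of 24
Conditions: TsNHNH2 (1.05 equiv), THF, 0 °C to rt
Reagents that add atoms: p-toluenesulfonyl hydrazide, Cc1ccc(cc1)S(=O)(=O)NN
Why: Hydrazone condensation, in which the aldehyde should react much faster than the α-branched ring ketone, and the β-bromo aldehyde cannot eliminate because it has no α-hydrogen.

Step 18
Reactants: 25 aldehyde N-tosylhydrazone
Product: 26 (1R,4aS,5R,6R,8aR)-6-bromo-5-[(3R)-3-bromo-4-chloro-4-methylpentyl]-1-[(3,5-dibromo-2-hydroxyphenyl)methyl]-5,8a-dimethyloctahydronaphthalen-2(1H)-one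
Conditions: catecholborane, CHCl3, 0 °C; then NaOAc·3H2O, 60 °C
Reagents that add atoms: none
Why: Catecholborane variant of the Caglioti reduction (hydroboration of C=N, then loss of sulfinate and N2 from the diazene) should turn the formyl group into the axial C5 methyl without reducing the alkyl or aryl bromides or, at 0 °C, the hindered ketone.

Step 19
Reactants: 26 C1-epimeric ketone
Product: 27 (1S,4aS,5R,6R,8aR)-6-bromo-5-[(3R)-3-bromo-4-chloro-4-methylpentyl]-1-[(3,5-dibromo-2-hydroxyphenyl)methyl]-5,8a-dimethyloctahydronaphthalen-2(1H)-one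
Conditions: DBU, CH2Cl2, rt
Reagents that add atoms: none
Why: Base-mediated epimerisation through the enolate, in which the arylmethyl group should settle equatorial (cis to the angular methyl) on the trans-decalin as in 8-oxo drimane and labdane ketones, while the equatorial ring bromide has no antiperiplanar hydrogen for E2.

Step 20
Reactants: 27 ketone
Product: 28 2,4-dibromo-6-{[(1R,4aS,5R,6R,8aS)-6-bromo-5-[(3R)-3-bromo-4-chloro-4-methylpentyl]-5,8a-dimethyl-2-methylidenedecahydronaphthalen-1-yl]methyl}phenol
Conditions: Cp2TiMe2 (4 equiv), toluene, 65 °C, dark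
Reagents that add atoms: dimethyltitanocene, C[Ti](C)(C1C=CC=C1)C1C=CC=C1
Why: Petasis methylenation of the hindered ketone with a non-basic titanium methylidene, so the C1 configuration and the three alkyl halides should survive, and the titanium phenoxide formed from the phenol is cleaved on work-up.

**Compound list**
1 | (E)-pent-3-en-2-one | C/C=C/C(C)=O | starting material
2 | (E)-2-[(triisopropylsilyl)oxy]penta-1,3-diene | C=C(O[Si](C(C)C)(C(C)C)C(C)C)/C=C/C | intermediate
3 | methyl acrylate | C=CC(=O)OC | starting material
4 | methyl (1S,2R)-2-methyl-4-[(triisopropylsilyl)oxy]cyclohex-3-ene-1-carboxylate (cis) | COC(=O)[C@H]1CCC(O[Si](C(C)C)(C(C)C)C(C)C)=C[C@H]1C | intermediate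
5 | methyl (1S)-2-methyl-4-oxocyclohex-2-ene-1-carboxylate | COC(=O)[C@H]1CCC(=O)C=C1C | intermediate
6 | but-3-en-1-ylmagnesium bromide | C=CCC[Mg]Br | starting material
7 | methyl (1S,2S)-2-(but-3-en-1-yl)-2-methyl-4-[(trimethylsilyl)oxy]cyclohex-3-ene-1-carboxylate (butenyl trans to ester) | COC(=O)[C@H]1CCC(O[Si](C)(C)C)=C[C@]1(C)CCC=C | intermediate
8 | 2-methylphenol | Cc1ccccc1O | starting material
9 | 2-methylphenyl pivalate | Cc1ccccc1OC(=O)C(C)(C)C | intermediate
10 | 2-(bromomethyl)phenyl pivalate | BrCc1ccccc1OC(=O)C(C)(C)C | intermediate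
11 | methyl (1S,2S,3R)-2-(but-3-en-1-yl)-2-methyl-4-oxo-3-{[2-(pivaloyloxy)phenyl]methyl}cyclohexane-1-carboxylate (benzyl trans to ring methyl) | O=C1CC[C@H](C(=O)OC)[C@@](C)(CCC=C)[C@H]1Cc1ccccc1OC(=O)C(C)(C)C | intermediate
12 | 2-{[2-(but-3-en-1-yl)-6-hydroxy-3-(hydroxymethyl)-2-methylcyclohexyl]methyl}phenol (ring stereocentres as in 11; secondary OH trans to ring methyl) | O[C@H]1CC[C@H](CO)[C@@](C)(CCC=C)[C@H]1Cc1ccccc1O | intermediate
13 | (1S,2R,3R)-2-(but-3-en-1-yl)-3-[(2-hydroxyphenyl)methyl]-2-methyl-4-oxocyclohexane-1-carbaldehyde | O=C1CC[C@H](C=O)[C@@](C)(CCC=C)[C@H]1Cc1ccccc1O | intermediate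
14 | 3-methylbut-2-en-1-ol | CC(C)=CCO | starting material
15 | (2R)-2-bromo-3-chloro-3-methylbutan-1-ol | OC[C@@H](Br)C(C)(C)Cl | intermediate
16 | (2R)-2-bromo-3-chloro-3-methylbutyl trifluoromethanesulfonate | O=S(=O)(OC[C@@H](Br)C(C)(C)Cl)C(F)(F)F | intermediate
17 | acetone N,N-dimethylhydrazone | CC(C)=NN(C)C | starting material
18 | (5R)-5-bromo-6-chloro-6-methylheptan-2-one N,N-dimethylhydrazone | CC(CC[C@@H](Br)C(C)(C)Cl)=NN(C)C | intermediate
19 | (5R)-5-bromo-6-chloro-6-methylheptan-2-one | CC(=O)CC[C@@H](Br)C(C)(C)Cl | intermediate
20 | (5R)-5-bromo-6-chloro-6-methylhept-1-en-2-yl trifluoromethanesulfonate | C=C(OS(=O)(=O)C(F)(F)F)CC[C@@H](Br)C(C)(C)Cl | intermediate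
21 | (2R,3R,4S)-3-(but-3-en-1-yl)-4-[(1R,5R)-5-bromo-6-chloro-1-hydroxy-6-methyl-2-methylideneheptyl]-2-[(2-hydroxyphenyl)methyl]-3-methylcyclohexan-1-one | O=C1CC[C@H]([C@@H](O)C(=C)CC[C@@H](Br)C(C)(C)Cl)[C@@](C)(CCC=C)[C@H]1Cc1ccccc1O | intermediate
22 | trans-fused 2-hydroxy-3-[(3R)-3-bromo-4-chloro-4-methylpentyl]-8-[(2-hydroxyphenyl)methyl]-7-methylbicyclo[5.4.0]undec-3-en-9-one ((R)-carbinol; arylmethyl trans to angular methyl) | O=C1CC[C@@H]2[C@@H](O)C(CC[C@@H](Br)C(C)(C)Cl)=CCC[C@@]2(C)[C@H]1Cc1ccccc1O | intermediate
23 | 22 with the phenol ring brominated para and ortho to OH (3,5-dibromo-2-hydroxyphenyl) | O=C1CC[C@@H]2[C@@H](O)C(CC[C@@H](Br)C(C)(C)Cl)=CCC[C@@]2(C)[C@H]1Cc1cc(Br)cc(Br)c1O | intermediate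
24 | bromo keto aldehyde: as 26 but with CHO in place of the C5 methyl [(1R,4aS,5R,6R,8aR) in the decalin locants of 28] | O=C1CC[C@@H]2[C@@](C=O)(CC[C@@H](Br)C(C)(C)Cl)[C@H](Br)CC[C@@]2(C)[C@H]1Cc1cc(Br)cc(Br)c1O | intermediate
25 | (E)-N-tosylhydrazone of the aldehyde group of 24 | O=C1CC[C@@H]2[C@@](/C=N/NS(=O)(=O)c3ccc(C)cc3)(CC[C@@H](Br)C(C)(C)Cl)[C@H](Br)CC[C@@]2(C)[C@H]1Cc1cc(Br)cc(Br)c1O | intermediate
26 | (1R,4aS,5R,6R,8aR)-6-bromo-5-[(3R)-3-bromo-4-chloro-4-methylpentyl]-1-[(3,5-dibromo-2-hydroxyphenyl)methyl]-5,8a-dimethyloctahydronaphthalen-2(1H)-one | O=C1CC[C@@H]2[C@@](C)(CC[C@@H](Br)C(C)(C)Cl)[C@H](Br)CC[C@@]2(C)[C@H]1Cc1cc(Br)cc(Br)c1O | intermediate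
27 | (1S,4aS,5R,6R,8aR)-6-bromo-5-[(3R)-3-bromo-4-chloro-4-methylpentyl]-1-[(3,5-dibromo-2-hydroxyphenyl)methyl]-5,8a-dimethyloctahydronaphthalen-2(1H)-one | O=C1CC[C@@H]2[C@@](C)(CC[C@@H](Br)C(C)(C)Cl)[C@H](Br)CC[C@@]2(C)[C@@H]1Cc1cc(Br)cc(Br)c1O | intermediate
28 | 2,4-dibromo-6-{[(1R,4aS,5R,6R,8aS)-6-bromo-5-[(3R)-3-bromo-4-chloro-4-methylpentyl]-5,8a-dimethyl-2-methylidenedecahydronaphthalen-1-yl]methyl}phenol | C=C1CC[C@@H]2[C@@](C)(CC[C@@H](Br)C(C)(C)Cl)[C@H](Br)CC[C@@]2(C)[C@@H]1Cc1cc(Br)cc(Br)c1O | target

Total steps: 20. Longest linear sequence: 14 steps (steps 1–4, 7–9, 14–20).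

**Steps most likely to fail**

Step 16 (proposed new method). The bromonium ion may be captured by oxygen nucleophiles (bromoetherification, epoxide formation, succinimide or solvent capture), or it may form on the wrong alkene face faster than the ring bond migrates. The fallback sets out from 22 and returns to the route at 24, and it separates the events into two textbook reactions. NBS (3.1 equiv) in aqueous acetone at 0 °C should brominate the arene twice and convert the alkene into the Markovnikov anti bromohydrin, giving the bromo diol F1 (bromine on the former alkene CH, tertiary hydroxyl on the side-chain-bearing carbon), which can be purified and its face isomers separated. BF3·OEt2 in CH2Cl2 at −40 °C should then ionise the tertiary carbinol with assistance from the neighbouring bromine and trigger a classical pinacol rearrangement of the vicinal diol, with ring-bond shift and ring contraction, to 24.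

Step 14. Low-valent chromium and nickel may reduce the vicinal bromochloride of 20 with β-elimination, or the addition may proceed with poor facial control. The fallback sets out from 20 and returns at 21 without any stoichiometric reductant. Miyaura borylation of 20 (PdCl2(PPh3)2, bis(pinacolato)diboron, KOPh, toluene, 50 °C) should give the alkenyl pinacolboronate F2, and rhodium-catalysed 1,2-addition of F2 to aldehyde 13 (Rh(acac)(CO)2, dppf, DME–H2O, 60 °C), which is selective for aldehydes over ketones, should give 21.

Step 20. Carbonyl methylenation of the hindered ketone may be slow at 65 °C, so that loss of HBr or HCl from the side chain or enolisation at C1 competes. The fallback sets out from 27 and returns at 28 by a Peterson olefination in two stages. Me3SiCH2Li with CeCl3 (THF, −78 °C; a non-basic organocerium reagent) should add to the ketone and give the β-hydroxysilane F3, and KH in THF at 0 °C should then effect syn elimination to the exocyclic methylene of 28.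

**Further compounds**
F1 | step 16 | bromo diol: 23 with Br on the former alkene CH and a tertiary OH on the side-chain-bearing carbon (anti) | O=C1CC[C@@H]2[C@@H](O)[C@](O)(CC[C@@H](Br)C(C)(C)Cl)[C@H](Br)CC[C@@]2(C)[C@H]1Cc1cc(Br)cc(Br)c1O
F2 | step 14 | 2-[(5R)-5-bromo-6-chloro-6-methylhept-1-en-2-yl]-4,4,5,5-tetramethyl-1,3,2-dioxaborolane | C=C(B1OC(C)(C)C(C)(C)O1)CC[C@@H](Br)C(C)(C)Cl
F3 | step 20 | β-hydroxysilane: 27 with C2 as C(OH)CH2SiMe3 (OH axial, cis to the angular methyl) | C[Si](C)(C)C[C@@]1(O)CC[C@@H]2[C@@](C)(CC[C@@H](Br)C(C)(C)Cl)[C@H](Br)CC[C@@]2(C)[C@@H]1Cc1cc(Br)cc(Br)c1O
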